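## Retrosynthetic overview

- Hydrindane numbering is used: C1 (ethylidene), C2 (OAc), C3, C3a, C4 (=CH2), C5 (OH), C6 (O-angelate), C7 (isopropyl), C7a. The last operations are the angelate on C6–OH and the C4 methylene with C3a–H, both released from a C4(CH2Si)=C3a allylsilane by protodesilylation.
- Key disconnection: the cyclohexene ring, by a silicon-tethered intramolecular Diels–Alder reaction that makes C5–C6 and C7–C7a at once. The diene is C5=C4–C3a=C7a (a 1-silyloxy diene whose C3a=C7a bond lies in the cyclopentene ring); the dienophile is C6=C7 (the Z enol silyl ether of 3-methylbutanal).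
- Enabling feature: the vicinal oxygen pair on C5 and C6 of the six-membered ring. In the precursor both are enol oxygens, so one iPr2Si unit bridges them as a 1,3-dioxa-2-silolane ring that is not in the target and is cleaved afterwards; the C4 methylene is carried as CH2SiMe2Ph on the diene.
- Diene half: (S)-4-silyloxycyclopentenone, then alkynylation and oxidative transposition, Z-selective Wittig reaction, silylformylation of the enyne, and conjugate reduction.
- Ring order: cyclopentane ring (from the starting enone); then the cyclohexene ring and the temporary dioxasilolane ring together in the key step; then removal of the temporary ring.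

Key step: step 10

Assumption: (S)-4-[(tert-butyldimethylsilyl)oxy]cyclopent-2-en-1-one is taken as a commercial enantiopure starting material, and soft enolisation of 3-methylbutanal is taken to give mainly the Z enol silane (any E isomer of 13 is removed by fractional distillation).

## Route

Step 1
Reactants: 1 (S)-4-[(tert-butyldimethylsilyl)oxy]cyclopent-2-en-1-one; 2 ethynyltrimethylsilane
Product: 3 (1R,4S)-4-[(tert-butyldimethylsilyl)oxy]-1-[(trimethylsilyl)ethynyl]cyclopent-2-en-1-ol (hydroxyl cis to the silyloxy group)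
Conditions: 2, n-BuLi, THF, −78 °C; then 1, −78 °C; H2O quench
Reagents that add atoms: none
Why: 1,2-addition of a lithium acetylide to the enone carbonyl at low temperature, anti to the 4-silyloxy group; the new carbinol centre is removed again in step 2.

Step 2
Reactants: 3
Product: 4 (S)-5-[(tert-butyldimethylsilyl)oxy]-3-[(trimethylsilyl)ethynyl]cyclopent-2-en-1-one
Conditions: [C5H5NH][CrO3Cl] (pyridinium chlorochromate), 4 Å molecular sieves, CH2Cl2, rt
Reagents that add atoms: none
Why: Dauben–Babler oxidative 1,3-transposition of a tertiary allylic alcohol ([3,3] shift of the chromate ester, then oxidation) moves the carbonyl next to the silyloxy carbon without touching its configuration.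

Step 3
Reactants: 4; 5 ethyltriphenylphosphonium bromide
Product: 6 tert-butyl{[(1S,2Z)-2-ethylidene-4-[(trimethylsilyl)ethynyl]cyclopent-3-en-1-yl]oxy}dimethylsilane (ethylidene methyl on the side of the silyloxy carbon)
Conditions: 5, KN(SiMe3)2, THF, 0 °C; then 4, −78 → 0 °C
Reagents that add atoms: none
Why: Wittig olefination by 1,2-attack on the enone carbonyl; with α-alkoxy ketones unstabilised ylides place their substituent cis to the alkoxy-bearing carbon (Still's α-alkoxy ketone selectivity), which is the required Z ethylidene.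

Step 4
Reactants: 6
Product: 7 (1S,2Z)-2-ethylidene-4-ethynylcyclopent-3-en-1-ol
Conditions: Bu4NF·3H2O, THF, 0 °C
Reagents that add atoms: none
Why: fluoride cleaves the O–Si bond and the alkynyl C–Si bond in one desilylation; no base-sensitive leaving group is present.

Step 5
Reactants: 7
Product: 8 (1S,2Z)-2-ethylidene-4-ethynylcyclopent-3-en-1-yl acetate
Conditions: Ac2O, pyridine, 4-(dimethylamino)pyridine (cat.), CH2Cl2, 0 °C
Reagents that add atoms: acetic anhydride, CC(=O)OC(C)=O
Why: standard acylation of a secondary alcohol installs the C2 acetate of the target early, so that only the two six-ring oxygens need to be told apart later.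

Step 6
Reactants: 8
Product: 9 (1S,2Z)-4-[(1Z)-1-(dimethylphenylsilyl)-3-oxoprop-1-en-2-yl]-2-ethylidenecyclopent-3-en-1-yl acetate (formyl and silyl groups cis)
Conditions: Me2PhSiH, CO (1 atm), Rh2(O2CC3F7)4 (cat.), CH2Cl2, 0 °C → rt
Reagents that add atoms: dimethylphenylsilane, C[SiH](C)c1ccccc1; carbon monoxide, [C-]#[O+]
Why: rhodium-catalysed silylformylation of a terminal alkyne adds silyl to the terminal carbon and formyl to the internal carbon in a syn fashion, giving in one step C5 (the formyl carbon), C4 and the future methylene carbon bearing silicon.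

Step 7
Reactants: 9
Product: 10 (1S,2Z)-4-[1-(dimethylphenylsilyl)-3-oxopropan-2-yl]-2-ethylidenecyclopent-3-en-1-yl acetate (both epimers at the aldehyde α-carbon)
Conditions: [(Ph3P)CuH]6 (0.2 equiv), degassed wet benzene/THF, rt
Reagents that add atoms: none
Why: conjugate reduction of the enal by the phosphine-stabilised copper hydride (hydride to the silyl-bearing β-carbon, protonation of the copper enolate) leaves the isolated alkenes and the acetate untouched; the new α-centre is destroyed in step 9.

Step 8
Reactants: 11 3-methylbutanal; 12 dichlorodiisopropylsilane (3 equiv)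
Product: 13 chloro{[(1Z)-3-methylbut-1-en-1-yl]oxy}diisopropylsilane
Conditions: NaI, Et3N, MeCN, 0 °C → rt; pentane extraction, fractional distillation
Reagents that add atoms: none
Why: soft enolisation of the aldehyde (iodosilane formed in the flask, amine base) gives the enol silane with Z geometry predominating, and the excess of 12 keeps one Si–Cl bond for the second enol.

Step 9
Reactants: 10; 13
Product: 15 (1S,2Z)-2-ethylidene-4-{(1Z)-3-(dimethylphenylsilyl)-1-[({[(1Z)-3-methylbut-1-en-1-yl]oxy}diisopropylsilyl)oxy]prop-1-en-2-yl}cyclopent-3-en-1-yl acetate (dienol oxygen cis to CH2Si and trans to the ring), via potassium dienolate 14 (not isolated)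
Conditions: KN(SiMe3)2 (0.95 equiv), THF, −78 → −40 °C; then 13, −78 → 0 °C; chromatography on Et3N-deactivated silica
Reagents that add atoms: none
Why: deprotonation of the doubly activated α-C–H gives the extended dienolate, which is silylated on oxygen by the hindered chlorosilane; the oxygen is expected trans to the cyclopentenyl group because the cis isomer suffers allylic 1,3-strain in the planar trienolate.

Step 10
Reactants: 15
Product: 16 Diels–Alder adduct, the 5,6-O-(diisopropylsilanediyl) derivative of (1Z)-2-acetoxy-4-[(dimethylphenylsilyl)methyl]-1-ethylidene-7-isopropyl-2,3,5,6,7,7a-hexahydro-1H-indene-5,6-diol (C5–O and C6–O trans; C6–O and C7 isopropyl cis; C7 isopropyl trans to C1; C2 acetoxy trans to the C7a–C7 bond)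
Conditions: toluene (high dilution), 2,6-di-tert-butyl-4-methylphenol (cat.), base-washed sealed tube, 180 °C
Reagents that add atoms: none
Why: Proposed new method: thermal, concerted but asynchronous [4+2] cycloaddition of the 1-silyloxy diene C5=C4–C3a=C7a with the tethered Z enol ether C6=C7; neither partner is activated, so the three-atom O–Si–O tether with its geminal isopropyl groups has to supply the rate by proximity and fixes the regiochemistry (C5 to C6, C7a to C7) against the electronic preference, the closest known reactions being the thermal intramolecular Diels–Alder reactions of unactivated nona-1,3,8-trienes and of silicon-tethered trienes, which have not been shown for a bis(enoxy)silane. The cyclohexene ring closes in the [4+2] mode, and the temporary 1,3-dioxa-2-silolane ring closes as the five-membered ring of a type 1 intramolecular Diels–Alder reaction (tether on the diene terminus). C5 and C7a are set by the diene geometry (silyloxy group and ring carbon C1 both outside, hence cis) and C6 and C7 by the Z geometry of the enol ether (oxygen and isopropyl cis). The trans C5/C6 relationship comes from the exo, tether-anti (trans-fused) transition state, preferred because the endo alternative would push the Z isopropyl group under the diene against C3 and the CH2SiMe2Ph group and because no secondary orbital interaction favours endo. The absolute sense comes from C2: allylic 1,3-strain with the Z ethylidene methyl holds the acetoxy group pseudo-axial, so the dienophile adds to the opposite face of C7a. The step therefore needs exo and π-facial selectivity, while regioselectivity is secured by the tether.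

Step 11
Reactants: 16
Product: 17 (1Z)-4-[(dimethylphenylsilyl)methyl]-1-ethylidene-5,6-dihydroxy-7-isopropyl-2,3,5,6,7,7a-hexahydro-1H-inden-2-yl acetate (configurations as in 16)
Conditions: Et3N·3HF, THF, 0 °C
Reagents that add atoms: none
Why: fluoride cleaves the strained five-membered dialkylsilylene much faster than it attacks the allylsilane or the acetate, releasing the trans diol, whose ring now relaxes to the half-chair with C5–OH and C6–OH axial and the isopropyl group equatorial.

Step 12
Reactants: 17
Product: 18 (1Z,2S,3aR,5S,6S,7S,7aR)-1-ethylidene-5,6-dihydroxy-4-methylidene-7-(propan-2-yl)octahydro-1H-inden-2-yl acetate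
Conditions: CF3CO2H, CH2Cl2, −40 → −20 °C; NaHCO3 quench
Reagents that add atoms: none
Why: SE2' protodesilylation of the tetrasubstituted allylsilane (proton to C3a, loss of silicon from the β-silyl cation) gives the exocyclic methylene; C3a–H is set by axial protonation anti to the pseudo-axial C7a–H, on the face opposite the pseudo-axial C2 acetoxy group, which leads directly to the chair of the trans-fused hydrindane.

Step 13
Reactants: 18
Product: 19 (1Z,2S,3aR,5S,6S,7S,7aR)-1-ethylidene-6-hydroxy-4-methylidene-7-(propan-2-yl)-5-[(triethylsilyl)oxy]octahydro-1H-inden-2-yl acetate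
Conditions: Et3SiCl (1.05 equiv), imidazole, CH2Cl2, −20 °C
Reagents that add atoms: chlorotriethylsilane, CC[Si](Cl)(CC)CC
Why: selective silylation of the less hindered allylic C5 hydroxyl; the axial C6 hydroxyl is gauche to the equatorial isopropyl group (a neomenthol-like environment) and reacts more slowly, and any bis-silyl ether or regioisomer can be recycled by desilylation.

Step 14
Reactants: 19; 20 angelic acid, (2Z)-2-methylbut-2-enoic acid
Product: 21 (1Z,2S,3aR,5S,6S,7S,7aR)-2-acetoxy-1-ethylidene-4-methylidene-7-(propan-2-yl)-5-[(triethylsilyl)oxy]octahydro-1H-inden-6-yl (2Z)-2-methylbut-2-enoate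
Conditions: 20, 2,4,6-Cl3C6H2COCl, Et3N, toluene, rt; then 19, 80 °C (no nucleophilic catalyst)
Reagents that add atoms: none
Why: Yamaguchi esterification through the mixed anhydride, attacked at the less hindered angeloyl carbonyl; leaving out 4-(dimethylamino)pyridine avoids the addition–elimination that isomerises angelates to tiglates.

Step 15
Reactants: 21
Product: 22 (1Z,2S,3aR,5S,6S,7S,7aR)-2-acetoxy-1-ethylidene-5-hydroxy-4-methylidene-7-(propan-2-yl)octahydro-1H-inden-6-yl (2Z)-2-methylbut-2-enoate (target)
Conditions: HF·pyridine, pyridine/THF, 0 °C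
Reagents that add atoms: none
Why: buffered fluoride removes the triethylsilyl ether without affecting the acetate, the angelate or the two exocyclic alkenes; the trans-diaxial arrangement of C5–OH and the C6 ester excludes acyl migration.

## Compound list

1 | (S)-4-[(tert-butyldimethylsilyl)oxy]cyclopent-2-en-1-one | O=C1C=C[C@@H](O[Si](C)(C)C(C)(C)C)C1 | starting material
2 | ethynyltrimethylsilane | C#C[Si](C)(C)C | starting material
3 | (1R,4S)-4-[(tert-butyldimethylsilyl)oxy]-1-[(trimethylsilyl)ethynyl]cyclopent-2-en-1-ol | O[C@@]1(C#C[Si](C)(C)C)C=C[C@@H](O[Si](C)(C)C(C)(C)C)C1 | intermediate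
4 | (S)-5-[(tert-butyldimethylsilyl)oxy]-3-[(trimethylsilyl)ethynyl]cyclopent-2-en-1-one | C[Si](C)(C)C#CC1=CC(=O)[C@@H](O[Si](C)(C)C(C)(C)C)C1 | intermediate
5 | ethyltriphenylphosphonium bromide | CC[P+](c1ccccc1)(c1ccccc1)c1ccccc1.[Br-] | starting material
6 | tert-butyl{[(1S,2Z)-2-ethylidene-4-[(trimethylsilyl)ethynyl]cyclopent-3-en-1-yl]oxy}dimethylsilane | C[Si](C)(C)C#CC1=C/C(=C/C)[C@@H](O[Si](C)(C)C(C)(C)C)C1 | intermediate
7 | (1S,2Z)-2-ethylidene-4-ethynylcyclopent-3-en-1-ol | C#CC1=C/C(=C/C)[C@@H](O)C1 | intermediate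
8 | (1S,2Z)-2-ethylidene-4-ethynylcyclopent-3-en-1-yl acetate | C#CC1=C/C(=C/C)[C@@H](OC(C)=O)C1 | intermediate
9 | (1S,2Z)-4-[(1Z)-1-(dimethylphenylsilyl)-3-oxoprop-1-en-2-yl]-2-ethylidenecyclopent-3-en-1-yl acetate | O=C/C(=C\[Si](C)(C)c1ccccc1)C1=C/C(=C/C)[C@@H](OC(C)=O)C1 | intermediate
10 | (1S,2Z)-4-[1-(dimethylphenylsilyl)-3-oxopropan-2-yl]-2-ethylidenecyclopent-3-en-1-yl acetate (both α-epimers) | O=CC(C[Si](C)(C)c1ccccc1)C1=C/C(=C/C)[C@@H](OC(C)=O)C1 | intermediate
11 | 3-methylbutanal | CC(C)CC=O | starting material
12 | dichlorodiisopropylsilane | CC(C)[Si](Cl)(Cl)C(C)C | starting material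
13 | chloro{[(1Z)-3-methylbut-1-en-1-yl]oxy}diisopropylsilane | CC(C)/C=C\O[Si](Cl)(C(C)C)C(C)C | intermediate
14 | potassium dienolate of 10 (oxygen trans to the cyclopentenyl group) | [K+].[O-]/C=C(C[Si](C)(C)c1ccccc1)/C1=C/C(=C/C)[C@@H](OC(C)=O)C1 | intermediate
15 | (1S,2Z)-2-ethylidene-4-{(1Z)-3-(dimethylphenylsilyl)-1-[({[(1Z)-3-methylbut-1-en-1-yl]oxy}diisopropylsilyl)oxy]prop-1-en-2-yl}cyclopent-3-en-1-yl acetate | CC(C)/C=C\O[Si](C(C)C)(C(C)C)O/C=C(C[Si](C)(C)c1ccccc1)/C1=C/C(=C/C)[C@@H](OC(C)=O)C1 | intermediate
16 | Diels–Alder adduct: 5,6-O-(diisopropylsilanediyl) derivative of (1Z)-2-acetoxy-4-[(dimethylphenylsilyl)methyl]-1-ethylidene-7-isopropyl-2,3,5,6,7,7a-hexahydro-1H-indene-5,6-diol | C[Si](C)(c1ccccc1)CC=1[C@@H]3O[Si](C(C)C)(C(C)C)O[C@H]3[C@@H](C(C)C)[C@@H]2/C(=C/C)[C@@H](OC(C)=O)CC=12 | intermediate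
17 | (1Z)-4-[(dimethylphenylsilyl)methyl]-1-ethylidene-5,6-dihydroxy-7-isopropyl-2,3,5,6,7,7a-hexahydro-1H-inden-2-yl acetate | C[Si](C)(c1ccccc1)CC=1[C@H](O)[C@@H](O)[C@@H](C(C)C)[C@@H]2/C(=C/C)[C@@H](OC(C)=O)CC=12 | intermediate
18 | (1Z,2S,3aR,5S,6S,7S,7aR)-1-ethylidene-5,6-dihydroxy-4-methylidene-7-(propan-2-yl)octahydro-1H-inden-2-yl acetate | C=C1[C@H](O)[C@@H](O)[C@@H](C(C)C)[C@@H]2/C(=C/C)[C@@H](OC(C)=O)C[C@@H]12 | intermediate
19 | (1Z,2S,3aR,5S,6S,7S,7aR)-1-ethylidene-6-hydroxy-4-methylidene-7-(propan-2-yl)-5-[(triethylsilyl)oxy]octahydro-1H-inden-2-yl acetate | C=C1[C@H](O[Si](CC)(CC)CC)[C@@H](O)[C@@H](C(C)C)[C@@H]2/C(=C/C)[C@@H](OC(C)=O)C[C@@H]12 | intermediate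
20 | angelic acid, (2Z)-2-methylbut-2-enoic acid | C/C=C(/C)C(=O)O | starting material
21 | (1Z,2S,3aR,5S,6S,7S,7aR)-2-acetoxy-1-ethylidene-4-methylidene-7-(propan-2-yl)-5-[(triethylsilyl)oxy]octahydro-1H-inden-6-yl (2Z)-2-methylbut-2-enoate | C=C1[C@H](O[Si](CC)(CC)CC)[C@@H](OC(=O)/C(C)=C\C)[C@@H](C(C)C)[C@@H]2/C(=C/C)[C@@H](OC(C)=O)C[C@@H]12 | intermediate
22 | (1Z,2S,3aR,5S,6S,7S,7aR)-2-acetoxy-1-ethylidene-5-hydroxy-4-methylidene-7-(propan-2-yl)octahydro-1H-inden-6-yl (2Z)-2-methylbut-2-enoate | C=C1[C@H](O)[C@@H](OC(=O)/C(C)=C\C)[C@@H](C(C)C)[C@@H]2/C(=C/C)[C@@H](OC(C)=O)C[C@@H]12 | target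

## Step count and risks

Total step count: 15. Longest linear sequence: 14 steps (steps 1–7 and 9–15; step 8 prepares the tether reagent 13).

Steps most likely to fail:

1. Step 10 (proposed new method). The two electron-rich partners may not combine below the temperature at which the silyl enol ethers decompose, and exo (trans-fused) or π-facial selectivity may be poor. The fallback is a polarity-matched intermolecular Diels–Alder reaction that makes the same two bonds. It sets out from 10: deprotonation with KN(SiMe3)2 and O-silylation with t-BuMe2SiCl gives the tert-butyldimethylsilyl dienol ether F1. Its normal-demand cycloaddition with commercial (E)-3-methyl-1-nitrobut-1-ene (toluene, 60 °C) joins C5 to C6 and C7a to C7, giving the nitro adduct F2; the endo-nitro transition state places the isopropyl group trans to C1. A Nef reaction (KOt-Bu, THF, −78 °C, then aqueous TiCl3 buffered with NH4OAc) converts F2 into the C6 ketone F3. HF·pyridine then frees the C5 hydroxyl to give the hydroxy ketone F4. Hydroxyl-directed reduction with Me4NBH(OAc)3 (MeCN/AcOH, −20 °C) delivers hydride to C6 from the face of the C5 hydroxyl and gives the trans diol 17, where the route is rejoined.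

2. Step 9. Enol ether geometry may be lost (E/Z mixtures from the dienolate or carried in with 13), and C-silylation or self-condensation of the aldehyde may compete. The fallback reverses the order of assembly so that the geometry-critical Z enolate comes from a purified volatile precursor. It sets out from 10 (and 11): KN(SiMe3)2 followed by excess iPr2SiCl2 gives, after removal of the excess reagent in vacuum, the chloro(dienyloxy)diisopropylsilane F5. Separately the trimethylsilyl enol ether of 11 is made (Me3SiCl, Et3N, NaI) and its Z isomer, the Z trimethylsilyl enol ether F6, is isolated by fractional distillation. Cleavage of F6 with MeLi (THF, 0 °C) gives the lithium Z enolate F7 with retention of geometry, and O-silylation of F7 by F5 at −78 °C rejoins the route at 15.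

3. Step 14. Acylation of the hindered axial C6 hydroxyl may stall, and forcing conditions isomerise the angelate to the tiglate. The fallback builds the Z double bond after the acylation. It sets out from 19: esterification with 2-[bis(2,2,2-trifluoroethoxy)phosphoryl]propanoic acid (dicyclohexylcarbodiimide, 4-(dimethylamino)pyridine, CH2Cl2) gives the phosphonate ester F8. A Still–Gennari olefination of F8 with acetaldehyde (KN(SiMe3)2, 18-crown-6, THF, −78 °C) gives the Z-configured 2-methylbut-2-enoate and rejoins the route at 21.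

Further compounds

F1 | step 10 | (1S,2Z)-4-{(1Z)-1-[(tert-butyldimethylsilyl)oxy]-3-(dimethylphenylsilyl)prop-1-en-2-yl}-2-ethylidenecyclopent-3-en-1-yl acetate | CC(C)(C)[Si](C)(C)O/C=C(C[Si](C)(C)c1ccccc1)/C1=C/C(=C/C)[C@@H](OC(C)=O)C1
F2 | step 10 | (1Z)-5-[(tert-butyldimethylsilyl)oxy]-4-[(dimethylphenylsilyl)methyl]-1-ethylidene-7-isopropyl-6-nitro-2,3,5,6,7,7a-hexahydro-1H-inden-2-yl acetate (nitro cis to the C5 silyloxy group, isopropyl trans to C1) | C[Si](C)(c1ccccc1)CC=1[C@H](O[Si](C)(C)C(C)(C)C)[C@H]([N+](=O)[O-])[C@@H](C(C)C)[C@@H]2/C(=C/C)[C@@H](OC(C)=O)CC=12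
F3 | step 10 | (1Z)-5-[(tert-butyldimethylsilyl)oxy]-4-[(dimethylphenylsilyl)methyl]-1-ethylidene-7-isopropyl-6-oxo-2,3,5,6,7,7a-hexahydro-1H-inden-2-yl acetate | C[Si](C)(c1ccccc1)CC=1[C@H](O[Si](C)(C)C(C)(C)C)C(=O)[C@@H](C(C)C)[C@@H]2/C(=C/C)[C@@H](OC(C)=O)CC=12
F4 | step 10 | (1Z)-4-[(dimethylphenylsilyl)methyl]-1-ethylidene-5-hydroxy-7-isopropyl-6-oxo-2,3,5,6,7,7a-hexahydro-1H-inden-2-yl acetate | C[Si](C)(c1ccccc1)CC=1[C@H](O)C(=O)[C@@H](C(C)C)[C@@H]2/C(=C/C)[C@@H](OC(C)=O)CC=12
F5 | step 9 | (1S,2Z)-4-{(1Z)-1-[(chlorodiisopropylsilyl)oxy]-3-(dimethylphenylsilyl)prop-1-en-2-yl}-2-ethylidenecyclopent-3-en-1-yl acetate | CC(C)[Si](Cl)(C(C)C)O/C=C(C[Si](C)(C)c1ccccc1)/C1=C/C(=C/C)[C@@H](OC(C)=O)C1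
F6 | step 9 | trimethyl{[(1Z)-3-methylbut-1-en-1-yl]oxy}silane | CC(C)/C=C\O[Si](C)(C)C
F7 | step 9 | lithium (1Z)-3-methylbut-1-en-1-olate | [Li+].[O-]/C=C\C(C)C
F8 | step 14 | (1Z,2S,3aR,5S,6S,7S,7aR)-2-acetoxy-1-ethylidene-4-methylidene-7-(propan-2-yl)-5-[(triethylsilyl)oxy]octahydro-1H-inden-6-yl 2-[bis(2,2,2-trifluoroethoxy)phosphoryl]propanoate | C=C1[C@H](O[Si](CC)(CC)CC)[C@@H](OC(=O)C(C)P(=O)(OCC(F)(F)F)OCC(F)(F)F)[C@@H](C(C)C)[C@@H]2/C(=C/C)[C@@H](OC(C)=O)C[C@@H]12
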